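## The problem

The target is a trans-fused hydroazulene: a cyclopentane (C1–C5) fused through the C1–C5 bond to a cycloheptene (C1, C5–C10). Numbering used throughout: C1 methyl-bearing fusion carbon, C2/C3 cyclopentane methylenes, C4 isopropyl carbinol, C5 fusion CH, C6 veratroyloxy carbon, C7 methylene, C8=C9 alkene with methyl on C8, C10 angeloyloxy carbon; β is the face of the C1 methyl. Five stereocentres must be set: quaternary C1 (CH3 β), tertiary carbinol C4 (OH β, isopropyl α), C5 (H α), C6 (O α) and C10 (O α). C4 can be taken from the chiral pool and can steer C1 and C5 while the cyclopentane forms. The pseudo-axial C1 methyl then shields the β face of the seven-membered ring, so external reagents reach C9/C10 from the α face. The β hydroxyl at C4 can deliver hydride to the β face of C6. Two secondary alcohols carry different acyl groups and must be acylated in sequence while the tertiary C4 hydroxyl stays free. The angelate isomerises to the tiglate with base, nucleophiles or heat and accepts soft nucleophiles, so it must go on last. Intermediates with C4–OH next to a C6 ketone are open to retro-aldol cleavage and C5 epimerisation. The enabling feature is that C6 lies between C5 and C7 and can be a ketone carbon, so C5–C6–C7 can be an oxyallyl cation, while C8–C9–C10–C1 are contiguous and can be a diene. Diene terminus C1 is tied to C5 through C2–C4, so one (4+3) event can close both rings.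

## Retrosynthesis

The C10 O–acyl bond is cut first, giving diol 25 and angelic acid 26. The angelate would not survive selenolate, peracid or acylation catalysts, so it is introduced last. In 25 the only other hydroxyl is the unreactive tertiary one at C4. The forward step must acylate a neopentyl allylic alcohol without Z to E isomerisation.

Alcohol 25 is traced to the 9α,10α-epoxide 22 and this to alkene 21, which has its double bond at C9=C10. The ring-forming step leaves the alkene one position away from where the target has it and leaves C10 unoxidised. Epoxide opening at C9 by selenolate (23), oxidation (24) and syn elimination move the alkene to C8=C9 and keep oxygen on the α face of C10. A singlet-oxygen ene reaction would be shorter, but it delivers oxygen to the face of the hydrogen it removes from C8, which is β, and so would give the wrong C10 epimer. The forward steps require α-face epoxidation and a β hydrogen at C8.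

Ester 21 is cut at the C6 O–acyl bond to diol 19 and 3,4-dimethoxybenzoyl chloride 20. Diol 19 comes from β-hydroxy ketone 18 by hydroxyl-directed reduction, and 18 from silyl ether 17. Acylating C6 before C10–OH exists removes any selectivity problem between the two secondary alcohols. The forward reduction must deliver hydride from the β face, which an external reagent would avoid because of the C1 methyl.

Ketone 17 is cut at C1–C5 and C7–C8 to the acyclic dienyl chloromethyl ketone 15, through oxyallyl cation 16. Compared with stepwise annulation of either ring, this removes both rings and three stereocentres in one operation and leaves a chain with one stereocentre. The forward step must give trans fusion, the correct sense relative to C4, and 8α-methyl/8β-H. All three depend on an (E,E)-diene of defined geometry.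

The C6–C7 bond of 15 is cut to aldehyde 12 and chloroiodomethane 13, with chlorohydrin 14 as the oxidation precursor. The α-chloro ketone tolerates neither amide bases, organoaluminium reagents nor palladium coupling, so it is made immediately before the key step.

The diene of 12 (masked as acetal 11) is cut at C9–C10 to alkenyl iodide 9 and (E)-propenylboronic acid 10. Iodide 9 is cut at the C1–CH3 bond to alkyne 7. Direct olefination of methyl ketone 5 with a crotyl phosphonate would be shorter. It would, however, give poor E/Z control at C1=C10, because CH3 and CH2R differ little in size. Syn-carboalumination fixes this geometry unambiguously. The former ketone methyl becomes C10 and the new methyl becomes the C1 methyl.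

Alkyne 7 comes from keto acetal 5, and 5 from keto aldehyde 4, which is the ozonolysis product (via ozonide 3) of silyl ether 2 of (S)-terpinen-4-ol 1. The ring alkene carbons become C1 and C6, and the carbinol carbon is C4 in the required configuration. Silylation precedes ozonolysis so that no hemiketal or retro-aldol pathway opens. The acetal distinguishes the aldehyde from the ketone for the base and aluminium steps.

## Roads not taken

Alternative 1: The cyclopentane is bought and the C1–CH3 and C5–C6 bonds are cut. Copper-catalysed asymmetric conjugate addition of Al(CH3)3 to enone A2 would create quaternary C1, and the aluminium enolate would be trapped by aldehyde A3 to give aldol A1.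
- Merits: the absolute configuration at C1 comes from a catalyst, not from the optical purity of a terpene. Three stereocentres arise in one flask. A later C9–C10 closure would install the C10 oxygen directly, so no alkene has to be moved.
- Weak points: no ring closes. The C5 configuration rests on the enolate distinguishing CH3 from CH2OPMB at C1, and C6 on an aluminium aldol of low inherent selectivity. A3 is a β,γ-unsaturated aldehyde that conjugates readily, and A1 is a retro-aldol-prone β-hydroxy ketone. The isopropyl addition at C4 and the seven-ring closure remain, each with its own facial question.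
- Comparison: in control of C1 this road is better. The chosen plan offsets this by forming both rings and C1/C5 at once, with C4 present from the start.

Alternative 2: The C3–C4 bond is cut. SmI2 (divalent samarium) would reduce the primary iodide of iodo ketone A5 and add C3 to the isopropyl ketone, closing the cyclopentane to A4.
- Merits: ketone–halide Barbier closures to cyclopentanols are dependable. A4 already holds all five stereocentres, with C6 and C10 oxygens under different protecting groups. Its endgame of two ordered acylations would be shorter and cleaner than the chosen one.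
- Weak points: the difficulty is moved into A5, a cycloheptene with quaternary C1 and three further stereocentres, for which this road offers no construction. C5 of A5 is α to the ketone and β to the C6 ether, so it can epimerise or eliminate. The C4 configuration depends on which ketone face the organosamarium reaches.
- Comparison: the endgame is superior, but the overall route is longer and its hardest part is unsolved. The chosen plan gives up endgame economy (three steps to move the alkene) for a precursor available in nine steps.

Alternative 3: The C1–C10 bond is cut. Heating cis-divinylcyclopropane A7 would break C6–C8 and form C1–C10 through a boat transition state, giving A6.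
- Merits: A6 has oxygen on C10 with the right configuration (from the (E)-alkoxyvinyl group), the alkene at C8=C9, C6 at ketone level and quaternary C1, all from one stereospecific step. In oxidation-pattern economy it is better than the chosen plan.
- Weak points: the cyclopentenyl terminus C1 is fully substituted, so its methyl must point inward in the boat, which raises the barrier. A7 needs a siloxycyclopropane of defined configuration relative to C4. C5 must later be set by protonation of the enol ether, with no clear bias toward trans fusion.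
- Comparison: the chosen plan has a far simpler precursor and sets C5 within the ring-forming step, at the price of the later alkene transposition.

Key step: step 10

Assumption: (S)-(+)-terpinen-4-ol is taken to be available in high enantiomeric purity, since the absolute configuration of the whole route rests on its carbinol carbon.

Step 1
Reactants: 1 (S)-terpinen-4-ol
Product: 2 (S)-terpinen-4-ol triethylsilyl ether
Conditions: Et3SiOTf, 2,6-lutidine, CH2Cl2, −78 → 0 °C
Reagents that add atoms: triethylsilyl trifluoromethanesulfonate, CC[Si](CC)(CC)OS(=O)(=O)C(F)(F)F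
Why: Silyl triflate silylation of a tertiary alcohol; protecting before ozonolysis prevents hemiketal formation and retro-aldol cleavage of the β-oxygenated carbonyl compounds that follow, and no stereocentre is touched.

Step 2
Reactants: 2 (S)-terpinen-4-ol triethylsilyl ether
Product: 4 (3S)-6-oxo-3-(propan-2-yl)-3-(triethylsilyloxy)heptanal, via ozonide 3 (not isolated)
Conditions: O3, CH2Cl2, −78 °C; then PPh3, −78 °C → rt
Reagents that add atoms: ozone, [O-][O+]=O
Why: Ozonolysis (Criegee mechanism) of the only alkene with reductive work-up of ozonide 3; the alkene carbons become the methyl ketone (C1) and the aldehyde (C6), and C4 is unaffected.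

Step 3
Reactants: 4 (3S)-6-oxo-3-(propan-2-yl)-3-(triethylsilyloxy)heptanal
Product: 5 (5S)-7,7-dimethoxy-5-(propan-2-yl)-5-(triethylsilyloxy)heptan-2-one
Conditions: HC(OCH3)3, CeCl3·7H2O (cat.), CH3OH, rt
Reagents that add atoms: trimethyl orthoformate, COC(OC)OC
Why: Lanthanide-catalysed acetalisation converts aldehydes far faster than ketones, so C6 is masked selectively against the amide base and organoaluminium reagent to come.

Step 4
Reactants: 5 (5S)-7,7-dimethoxy-5-(propan-2-yl)-5-(triethylsilyloxy)heptan-2-one
Product: 7 (3S)-1,1-dimethoxy-3-(propan-2-yl)-3-(triethylsilyloxy)hept-6-yne, via enol phosphate 6 (not isolated)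
Conditions: LiN(i-Pr)2, THF, −78 °C; ClP(O)(OEt)2, −78 °C → rt; LiN(i-Pr)2 (2.3 equiv), −78 °C → rt; H2O
Reagents that add atoms: none
Why: Kinetic enolisation at the methyl group, O-phosphorylation and base-induced elimination of the enol phosphate (methyl ketone to terminal alkyne protocol); acetal and silyl ether are inert to amide base.

Step 5
Reactants: 7 (3S)-1,1-dimethoxy-3-(propan-2-yl)-3-(triethylsilyloxy)hept-6-yne
Product: 9 (3S,6E)-7-iodo-1,1-dimethoxy-6-methyl-3-(propan-2-yl)-3-(triethylsilyloxy)hept-6-ene, via alkenylalane 8 (not isolated)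
Conditions: Al(CH3)3, Cp2ZrCl2 (20 mol %), H2O (1 equiv), CH2Cl2, −20 °C; then I2, THF, −20 °C
Reagents that add atoms: trimethylaluminium, C[Al](C)C; iodine, II
Why: Negishi zirconium-catalysed carboalumination adds CH3 and Al syn across the alkyne with methyl on the internal carbon, and iodinolysis with retention fixes the (E) geometry of the future C1=C10 bond (chain trans to iodine).

Step 6
Reactants: 9 (3S,6E)-7-iodo-1,1-dimethoxy-6-methyl-3-(propan-2-yl)-3-(triethylsilyloxy)hept-6-ene; 10 (E)-prop-1-en-1-ylboronic acid
Product: 11 (3S,6E,8E)-1,1-dimethoxy-6-methyl-3-(propan-2-yl)-3-(triethylsilyloxy)deca-6,8-diene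
Conditions: Pd(PPh3)4 (5 mol %), K3PO4, THF/H2O, 50 °C
Reagents that add atoms: none
Why: Suzuki–Miyaura coupling forms C9–C10 with retention at both alkenyl partners, so the (E,E)-diene geometry follows from 9 and 10.

Step 7
Reactants: 11 (3S,6E,8E)-1,1-dimethoxy-6-methyl-3-(propan-2-yl)-3-(triethylsilyloxy)deca-6,8-diene
Product: 12 (3S,6E,8E)-6-methyl-3-(propan-2-yl)-3-(triethylsilyloxy)deca-6,8-dienal
Conditions: PPTS (cat.), acetone/H2O, 40 °C
Reagents that add atoms: water, O
Why: Acid-catalysed acetal hydrolysis under conditions too mild to cleave the tertiary silyl ether or isomerise the diene.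

Step 8
Reactants: 12 (3S,6E,8E)-6-methyl-3-(propan-2-yl)-3-(triethylsilyloxy)deca-6,8-dienal; 13 chloroiodomethane
Product: 14 (4S,7E,9E)-1-chloro-7-methyl-4-(propan-2-yl)-4-(triethylsilyloxy)undeca-7,9-dien-2-ol (both C2 epimers)
Conditions: CH3Li·LiBr, THF, −78 °C (carbenoid generated in the presence of 12); NH4Cl (aq), −78 °C
Reagents that add atoms: none
Why: Barbier-type addition of chloromethyllithium, formed by iodine–lithium exchange, to the aldehyde forms C6–C7; cold protonation keeps the chlorohydrin from closing to the epoxide, and the new carbinol centre is oxidised in the next step.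

Step 9
Reactants: 14 (4S,7E,9E)-1-chloro-7-methyl-4-(propan-2-yl)-4-(triethylsilyloxy)undeca-7,9-dien-2-ol
Product: 15 (4S,7E,9E)-1-chloro-7-methyl-4-(propan-2-yl)-4-(triethylsilyloxy)undeca-7,9-dien-2-one
Conditions: Dess–Martin periodinane, NaHCO3, CH2Cl2, 0 °C → rt
Reagents that add atoms: none
Why: Dess–Martin oxidation of a secondary alcohol under buffered, non-basic conditions that spare the diene, the silyl ether and the α-chloro ketone formed.

Step 10
Reactants: 15 (4S,7E,9E)-1-chloro-7-methyl-4-(propan-2-yl)-4-(triethylsilyloxy)undeca-7,9-dien-2-one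
Product: 17 trans-fused hydroazul-9-en-6-one (1β,8α-dimethyl; 4α-isopropyl; 4β-triethylsilyloxy; 5α-H), via oxyallyl cation 16 (not isolated)
Conditions: Et3N (2 equiv), CF3CH2OH, 0.01 M, 0 °C → rt
Reagents that add atoms: none
Why: The amine enolises 15 toward C5 and, in the ionising solvent, chloride leaves C7 to give oxyallyl cation 16 with C4 syn to the oxygen, which adds across the termini of the s-cis (E,E)-diene. The closest known reaction type is the (4+3) cycloaddition of α-halo-ketone-derived oxyallyl cations with 1,3-dienes in fluorinated alcohols, including intramolecular cases that give 5,7-fused ketones. The cyclopentane closes by bonding cation terminus C5 to diene terminus C1 across the three-atom tether C2–C4, and the cycloheptenone closes through the second bond C7–C8 of the cycloaddition itself. Suprafacial addition places the two outer diene substituents, the tether at C1 and the methyl at C8, cis on the new ring, so 8α-methyl/8β-H follows from the E,E geometry. Trans fusion (C1 methyl β, C5 hydrogen α) follows from the extended arrangement in which the C–O of the cation points away from C9–C10; the compact arrangement would give the cis-fused isomer. The sense relative to C4 is set by that centre: with the tether bridging to the diene, the isopropyl group should turn toward C5–H and away from the cation C6–O, the smaller silyloxy group lying next to it, which leads to the 4β-silyloxy, 5α-H, 1β-methyl isomer. The step needs a geometrically pure diene (secured by steps 5 and 6), no free hydroxyl at C4 (the silyl ether blocks O-alkylation and retro-aldol cleavage) and high dilution.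

Step 11
Reactants: 17 trans-fused hydroazul-9-en-6-one (4β-triethylsilyloxy)
Product: 18 4β-hydroxy-1β,8α-dimethyl-4α-isopropyl-5α-H-hydroazul-9-en-6-one
Conditions: HF·pyridine, pyridine, THF, 0 °C → rt
Reagents that add atoms: none
Why: Fluoride-mediated silyl ether cleavage under non-basic conditions, which avoids retro-aldol opening of the β-hydroxy ketone and epimerisation at C5.

Step 12
Reactants: 18 4β-hydroxy-1β,8α-dimethyl-4α-isopropyl-5α-H-hydroazul-9-en-6-one
Product: 19 1β,8α-dimethyl-4α-isopropyl-5α-H-hydroazul-9-ene-4β,6α-diol
Conditions: Me4N[BH(OAc)3], CH3CN/AcOH, −30 → −20 °C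
Reagents that add atoms: none
Why: Evans–Saksena directed reduction: the C4 hydroxyl binds boron and delivers hydride intramolecularly to the β face of the C6 carbonyl, giving the 6α-alcohol; the reagent is too weak for competing external attack.

Step 13
Reactants: 19 1β,8α-dimethyl-4α-isopropyl-5α-H-hydroazul-9-ene-4β,6α-diol; 20 3,4-dimethoxybenzoyl chloride
Product: 21 6α-(3,4-dimethoxybenzoyloxy)-1β,8α-dimethyl-4α-isopropyl-5α-H-hydroazul-9-en-4β-ol
Conditions: Et3N, DMAP (cat.), CH2Cl2, 0 °C → rt
Reagents that add atoms: none
Why: DMAP-catalysed acylation distinguishes the secondary C6 hydroxyl from the tertiary C4 hydroxyl, the only other one present.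

Step 14
Reactants: 21 6α-(3,4-dimethoxybenzoyloxy)-1β,8α-dimethyl-4α-isopropyl-5α-H-hydroazul-9-en-4β-ol
Product: 22 9α,10α-epoxide of 21
Conditions: mCPBA, NaHCO3, CH2Cl2, 0 °C
Reagents that add atoms: 3-chloroperoxybenzoic acid, OOC(=O)c1cccc(Cl)c1
Why: Prilezhaev epoxidation of the cis-disubstituted alkene anti to the pseudo-axial C1 methyl should place oxygen on the α face, setting C9 and C10; the C4 hydroxyl lies on the far side of the cyclopentane and cannot direct the peracid.

Step 15
Reactants: 22 9α,10α-epoxide of 21
Product: 25 6α-(3,4-dimethoxybenzoyloxy)-1β,8-dimethyl-4α-isopropyl-5α-H-hydroazul-8-ene-4β,10α-diol, via hydroxy selenide 23 (not isolated), via selenoxide 24 (not isolated)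
Conditions: PhSeSePh, NaBH4, EtOH, rt → 50 °C; then THF, pyridine, 30% H2O2, 0 °C → rt
Reagents that add atoms: none
Why: Selenolate opens the epoxide at C9 with inversion (neopentyl C10 is blocked; trans-diaxial, Fürst–Plattner), and selenoxide syn elimination uses the cis hydrogen at C8 in preference to the carbinol hydrogen, giving C8=C9 and the 10α-alcohol (epoxide to allylic alcohol transposition).

Step 16
Reactants: 25 6α-(3,4-dimethoxybenzoyloxy)-1β,8-dimethyl-4α-isopropyl-5α-H-hydroazul-8-ene-4β,10α-diol; 26 angelic acid
Product: 27 target, 10α-[(Z)-2-methylbut-2-enoyloxy]-6α-(3,4-dimethoxybenzoyloxy)-1β,8-dimethyl-4α-isopropyl-5α-H-hydroazul-8-en-4β-ol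
Conditions: 26, 2,4,6-trichlorobenzoyl chloride, Et3N, toluene, rt; then 25, toluene, 80 °C
Reagents that add atoms: none
Why: Yamaguchi-type mixed-anhydride esterification without a nucleophilic catalyst, conditions under which angelates are transferred without Z to E isomerisation; the tertiary C4 hydroxyl does not react.

## Compound list

1 | (S)-terpinen-4-ol | CC1=CC[C@](O)(C(C)C)CC1 | starting material
2 | (S)-terpinen-4-ol triethylsilyl ether | CC1=CC[C@](O[Si](CC)(CC)CC)(C(C)C)CC1 | intermediate
3 | ozonide (1,2,4-trioxolane) of 2 | CC12CC[C@@](O[Si](CC)(CC)CC)(C(C)C)CC(OO1)O2 | intermediate (not isolated)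
4 | (3S)-6-oxo-3-(propan-2-yl)-3-(triethylsilyloxy)heptanal | CC(=O)CC[C@@](O[Si](CC)(CC)CC)(C(C)C)CC=O | intermediate
5 | (5S)-7,7-dimethoxy-5-(propan-2-yl)-5-(triethylsilyloxy)heptan-2-one | CC(=O)CC[C@@](O[Si](CC)(CC)CC)(C(C)C)CC(OC)OC | intermediate
6 | diethyl (5S)-7,7-dimethoxy-5-(propan-2-yl)-5-(triethylsilyloxy)hept-1-en-2-yl phosphate | C=C(OP(=O)(OCC)OCC)CC[C@@](O[Si](CC)(CC)CC)(C(C)C)CC(OC)OC | intermediate (not isolated)
7 | (3S)-1,1-dimethoxy-3-(propan-2-yl)-3-(triethylsilyloxy)hept-6-yne | C#CCC[C@@](O[Si](CC)(CC)CC)(C(C)C)CC(OC)OC | intermediate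
8 | dimethyl[(1E,5S)-7,7-dimethoxy-2-methyl-5-(propan-2-yl)-5-(triethylsilyloxy)hept-1-en-1-yl]alane | C[Al](C)/C=C(\C)CC[C@@](O[Si](CC)(CC)CC)(C(C)C)CC(OC)OC | intermediate (not isolated)
9 | (3S,6E)-7-iodo-1,1-dimethoxy-6-methyl-3-(propan-2-yl)-3-(triethylsilyloxy)hept-6-ene | I/C=C(\C)CC[C@@](O[Si](CC)(CC)CC)(C(C)C)CC(OC)OC | intermediate
10 | (E)-prop-1-en-1-ylboronic acid | C/C=C/B(O)O | starting material
11 | (3S,6E,8E)-1,1-dimethoxy-6-methyl-3-(propan-2-yl)-3-(triethylsilyloxy)deca-6,8-diene | C/C=C/C=C(\C)CC[C@@](O[Si](CC)(CC)CC)(C(C)C)CC(OC)OC | intermediate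
12 | (3S,6E,8E)-6-methyl-3-(propan-2-yl)-3-(triethylsilyloxy)deca-6,8-dienal | C/C=C/C=C(\C)CC[C@@](O[Si](CC)(CC)CC)(C(C)C)CC=O | intermediate
13 | chloroiodomethane | ClCI | starting material
14 | (4S,7E,9E)-1-chloro-7-methyl-4-(propan-2-yl)-4-(triethylsilyloxy)undeca-7,9-dien-2-ol, both C2 epimers | C/C=C/C=C(\C)CC[C@@](O[Si](CC)(CC)CC)(C(C)C)CC(O)CCl | intermediate
15 | (4S,7E,9E)-1-chloro-7-methyl-4-(propan-2-yl)-4-(triethylsilyloxy)undeca-7,9-dien-2-one | C/C=C/C=C(\C)CC[C@@](O[Si](CC)(CC)CC)(C(C)C)CC(=O)CCl | intermediate
16 | oxyallyl cation (C5–C6–C7) of 15, C4 syn to oxygen | C/C=C/C=C(\C)CC[C@@](O[Si](CC)(CC)CC)(C(C)C)/C=C(\[O-])[CH2+] | intermediate (not isolated)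
17 | trans-fused hydroazul-9-en-6-one: 1β,8α-dimethyl, 4α-isopropyl, 4β-triethylsilyloxy, 5α-H | C1=C[C@H](C)CC(=O)[C@@H]2[C@]1(C)CC[C@@]2(O[Si](CC)(CC)CC)C(C)C | intermediate
18 | 4β-hydroxy-1β,8α-dimethyl-4α-isopropyl-5α-H-hydroazul-9-en-6-one | C1=C[C@H](C)CC(=O)[C@@H]2[C@]1(C)CC[C@@]2(O)C(C)C | intermediate
19 | 1β,8α-dimethyl-4α-isopropyl-5α-H-hydroazul-9-ene-4β,6α-diol | C1=C[C@H](C)C[C@H](O)[C@@H]2[C@]1(C)CC[C@@]2(O)C(C)C | intermediate
20 | 3,4-dimethoxybenzoyl chloride | COc1ccc(C(=O)Cl)cc1OC | starting material
21 | 6α-(3,4-dimethoxybenzoyloxy)-1β,8α-dimethyl-4α-isopropyl-5α-H-hydroazul-9-en-4β-ol | C1=C[C@H](C)C[C@H](OC(=O)c3ccc(OC)c(OC)c3)[C@@H]2[C@]1(C)CC[C@@]2(O)C(C)C | intermediate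
22 | 9α,10α-epoxide of 21 (oxirane oxygen α) | O1[C@@H]2[C@H]1[C@H](C)C[C@H](OC(=O)c3ccc(OC)c(OC)c3)[C@@H]4[C@]2(C)CC[C@@]4(O)C(C)C | intermediate
23 | 9β-phenylselanyl-10α-hydroxy compound from 22 | O[C@@H]1[C@@H]([Se]c3ccccc3)[C@H](C)C[C@H](OC(=O)c4ccc(OC)c(OC)c4)[C@@H]2[C@]1(C)CC[C@@]2(O)C(C)C | intermediate (not isolated)
24 | selenoxide of 23 | O[C@@H]1[C@@H]([Se](=O)c3ccccc3)[C@H](C)C[C@H](OC(=O)c4ccc(OC)c(OC)c4)[C@@H]2[C@]1(C)CC[C@@]2(O)C(C)C | intermediate (not isolated)
25 | 6α-(3,4-dimethoxybenzoyloxy)-1β,8-dimethyl-4α-isopropyl-5α-H-hydroazul-8-ene-4β,10α-diol | O[C@@H]1C=C(C)C[C@H](OC(=O)c3ccc(OC)c(OC)c3)[C@@H]2[C@]1(C)CC[C@@]2(O)C(C)C | intermediate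
26 | angelic acid, (Z)-2-methylbut-2-enoic acid | C/C=C(/C)C(=O)O | starting material
27 | 10α-angeloyloxy-6α-(3,4-dimethoxybenzoyloxy)-1β,8-dimethyl-4α-isopropyl-5α-H-hydroazul-8-en-4β-ol | C/C=C(/C)C(=O)O[C@@H]1C=C(C)C[C@H](OC(=O)c2ccc(OC)c(OC)c2)[C@@H]2[C@]1(C)CC[C@@]2(O)C(C)C | target

## Step count and least certain steps

Total: 16 steps, all in one linear sequence from 1 (longest linear sequence 16). Compounds 10, 13, 20 and 26 are purchased.

Step 10 (key step). The most likely failure is interception of the weakly stabilised, monoalkyl oxyallyl cation (solvent capture, alkylation of the amine, Favorskii-type rearrangement) before it bonds to the fully substituted diene terminus C1, whose inner methyl strains the s-cis conformer. A stepwise course would also erode the stereospecificity at C8 and the fusion. The facial preference imposed by C4 is the second uncertainty. Fallback: from aldehyde 12, add dichloromethyllithium (CH2Cl2, LiN(i-Pr)2, −78 °C) to give the dichloromethyl carbinol F1, and oxidise with Dess–Martin periodinane to the dichloromethyl ketone F2. Its chlorine-stabilised, longer-lived oxyallyl cation should cyclise under the same amine/trifluoroethanol conditions to the 7-chloro cycloadduct F3. Reductive dechlorination with Zn in AcOH then returns to the route at 17.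

Step 5. The dimethyl acetal may be ionised or methylated by the Lewis-acidic aluminium/zirconium mixture. Fallback: from alkyne 7, copper-catalysed syn-methylboration (B2pin2, CuCl, phosphine ligand, NaOt-Bu, CH3I) gives the (E)-alkenyl pinacol boronate F4 under conditions that leave acetals untouched. Suzuki coupling of F4 with (E)-1-bromoprop-1-ene (Pd(PPh3)4, K3PO4) then returns to the route at 11.

Step 12. Ligand exchange at the hindered tertiary hydroxyl may be slow, so external hydride delivery from the α face could compete and give the 6β-alcohol. Fallback: from 18, reduce with LiBH(s-Bu)3, which should attack from the open α face and give the 6β-alcohol F5 deliberately. Then invert C6 while installing the ester by a Mitsunobu reaction with 3,4-dimethoxybenzoic acid (PPh3, diisopropyl azodicarboxylate), returning at 21.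

Step 14. Facial selectivity may be poor or reversed, because the α face carries the axial hydrogens at C5 and C7 and the ring body. Fallback, for the case where the reagent prefers the β face: from 21, NBS in aqueous THF forms the β-bromonium ion, which water opens from the α face to the bromohydrin F6. Closure with DBU turns the same facial preference into the α-epoxide 22.

Step 15. Opening at C9 may be sluggish, and the heat needed may cost the veratrate through ethanolysis or reduction. Fallback: postpone the first esterification. From diol 19, epoxidise to the epoxy diol F7, open with selenolate at higher temperature to the hydroxy selenide F8, oxidise to the selenoxide F9 and eliminate to the triol F10. Then acylate the less hindered C6 hydroxyl with 20 in preference to the neopentyl C10 hydroxyl, returning at 25.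

Step 16. Z to E isomerisation to the tiglate and slow acylation of the neopentyl C10 hydroxyl are the risks. Fallback: from 25, esterify with 2-[bis(2,2,2-trifluoroethoxy)phosphoryl]propanoic acid (DCC, DMAP) to the phosphonate ester F11. Then build the (Z)-2-methylbut-2-enoate in place by Still–Gennari olefination with acetaldehyde (KN(SiMe3)2, 18-crown-6, THF, −78 °C), arriving at 27.

## Further compounds

F1 | step 10 | (4S,7E,9E)-1,1-dichloro-7-methyl-4-(propan-2-yl)-4-(triethylsilyloxy)undeca-7,9-dien-2-ol | C/C=C/C=C(\C)CC[C@@](O[Si](CC)(CC)CC)(C(C)C)CC(O)C(Cl)Cl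
F2 | step 10 | (4S,7E,9E)-1,1-dichloro-7-methyl-4-(propan-2-yl)-4-(triethylsilyloxy)undeca-7,9-dien-2-one | C/C=C/C=C(\C)CC[C@@](O[Si](CC)(CC)CC)(C(C)C)CC(=O)C(Cl)Cl
F3 | step 10 | 7-chloro derivative of 17 (C7 epimers) | C1=C[C@H](C)C(Cl)C(=O)[C@@H]2[C@]1(C)CC[C@@]2(O[Si](CC)(CC)CC)C(C)C
F4 | step 5 | 2-[(1E,5S)-7,7-dimethoxy-2-methyl-5-(propan-2-yl)-5-(triethylsilyloxy)hept-1-en-1-yl]-4,4,5,5-tetramethyl-1,3,2-dioxaborolane | CC1(C)OB(/C=C(\C)CC[C@@](O[Si](CC)(CC)CC)(C(C)C)CC(OC)OC)OC1(C)C
F5 | step 12 | 1β,8α-dimethyl-4α-isopropyl-5α-H-hydroazul-9-ene-4β,6β-diol | C1=C[C@H](C)C[C@@H](O)[C@@H]2[C@]1(C)CC[C@@]2(O)C(C)C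
F6 | step 14 | 10β-bromo-9α-hydroxy bromohydrin of 21 | Br[C@H]1[C@H](O)[C@H](C)C[C@H](OC(=O)c3ccc(OC)c(OC)c3)[C@@H]2[C@]1(C)CC[C@@]2(O)C(C)C
F7 | step 15 | 9α,10α-epoxide of diol 19 | O1[C@@H]2[C@H]1[C@H](C)C[C@H](O)[C@@H]4[C@]2(C)CC[C@@]4(O)C(C)C
F8 | step 15 | 9β-phenylselanyl-1β,8α-dimethyl-4α-isopropyl-5α-H-perhydroazulene-4β,6α,10α-triol | O[C@@H]1[C@@H]([Se]c3ccccc3)[C@H](C)C[C@H](O)[C@@H]2[C@]1(C)CC[C@@]2(O)C(C)C
F9 | step 15 | selenoxide of F8 | O[C@@H]1[C@@H]([Se](=O)c3ccccc3)[C@H](C)C[C@H](O)[C@@H]2[C@]1(C)CC[C@@]2(O)C(C)C
F10 | step 15 | 1β,8-dimethyl-4α-isopropyl-5α-H-hydroazul-8-ene-4β,6α,10α-triol | O[C@@H]1C=C(C)C[C@H](O)[C@@H]2[C@]1(C)CC[C@@]2(O)C(C)C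
F11 | step 16 | 10-O-{2-[bis(2,2,2-trifluoroethoxy)phosphoryl]propanoyl} ester of 25 | CC(C(=O)O[C@@H]1C=C(C)C[C@H](OC(=O)c2ccc(OC)c(OC)c2)[C@@H]2[C@]1(C)CC[C@@]2(O)C(C)C)P(=O)(OCC(F)(F)F)OCC(F)(F)F
A1 | alternative 1 | aldol product with C1, C5, C6 set and the C7–C9 (Z)-vinyl iodide chain | I/C=C(/C)C[C@H](O)[C@H]1C(=O)CC[C@]1(C)COCc2ccc(OC)cc2
A2 | alternative 1 | 3-[(4-methoxybenzyloxy)methyl]cyclopent-2-en-1-one | O=C1C=C(COCc2ccc(OC)cc2)CC1
A3 | alternative 1 | (Z)-4-iodo-3-methylbut-3-enal | O=CC/C(C)=C\I
A4 | alternative 2 | hydroazulene with C4 tertiary alcohol, C6 methoxymethyl ether and C10 silyl ether | CC(C)(C)[Si](C)(C)O[C@@H]1C=C(C)C[C@H](OCOC)[C@@H]2[C@]1(C)CC[C@@]2(O)C(C)C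
A5 | alternative 2 | cycloheptene iodo ketone (C5 isobutyryl, C1 2-iodoethyl) | CC(C)(C)[Si](C)(C)O[C@@H]1C=C(C)C[C@H](OCOC)[C@@H](C(=O)C(C)C)[C@]1(C)CCI
A6 | alternative 3 | hydroazulene with C5=C6 silyl enol ether, C8=C9 alkene and C10 4-methoxybenzyl ether | COc1ccc(CO[C@@H]2C=C(C)CC(O[Si](C)(C)C(C)(C)C)=C3[C@]2(C)CC[C@@]3(O[Si](CC)(CC)CC)C(C)C)cc1
A7 | alternative 3 | cis-divinylcyclopropane (ring C6–C7–C8; cyclopentenyl on C6, (E)-alkoxyvinyl on C8) | COc1ccc(CO/C=C/[C@@]2(C)C[C@@]2(O[Si](C)(C)C(C)(C)C)C3=C(C)CC[C@@]3(O[Si](CC)(CC)CC)C(C)C)cc1
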